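Locants: flavanone numbering for 11 and 17–19 (O1, C2–C8a, primes for ring B, double primes C1''–C6'' for the side chain); primed acetophenone numbering for 6–10.

## The problem

- The target is a (2S)-flavanone whose ring A is fully substituted except at C6. It carries O1 and C4a of ring C, a free 5-OH, a 7-OMe and, at C8, a ten-carbon chain C1''H2–C2''H(isopropenyl)–C3''H2–C4''H2–C5''(OH)Me2. Ring B is a free resorcinol.
- Any acetophenone precursor of ring A has two oxygens ortho to the acyl carbon. The one next to the chain must become O1 and the other the 5-OH, otherwise the 6-alkyl isomer forms. The chain itself must enter between O1 and O7.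
- The two stereocentres, C2 (S) and C2'' (R), lie five bonds apart (C2–O1–C8a–C8–C1''–C2'') across a flat ring. Neither can direct the other, so each needs its own source of chirality.
- C2'' is the harder one: a tertiary allylic carbon with no heteroatom neighbour and two plain methylene substituents.
- The feature that opens the route is that C2'' carries an isopropenyl group and two CH2 arms, C1'' and C3''–C4''–C5''(Me). This is C4 of (R)-limonene with its ring arms C3 and C5–C6–C1(Me). Cutting the limonene C1=C2 bond, adding one methyl to C1 and replacing C2 by C8 of ring A gives the side chain in the right configuration.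
- C2 is labile: base opens ring C by E1cB (retro-oxa-Michael) to the chalcone, the more so once 5-OH and 2'-OH are free.
- The side chain forbids strong acid and hydrogenation. Protonation of the isopropenyl group gives a tertiary cation that the C5'' hydroxyl traps as a 2,2,6,6-tetramethyloxane, and a free phenol ortho to the chain closes a chroman.

## Retrosynthesis

**19 from 17.** Only O–C bonds of three acetals are cut. Methoxymethyl ethers are chosen because they survive butyllithium, zinc/nickel, the amide acetal and the rhodium step. The forward reaction must cleave them without Brønsted acid strong enough to protonate the isopropenyl group and without base.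

**17 from 11 and 16.** The C2–C1' bond is cut. The neighbouring cut, O1–C2 (closure of a chalcone), is reversible and under substrate control would give both C2 epimers, since C2'' is too far away to help. Conjugate arylation of the flat chromone 11 by the achiral boronic acid 16 sets C2 irreversibly, under neutral conditions and by the ligand alone. The forward step needs high facial selectivity on an electron-rich chromone with an ortho-substituted aryl donor.

**11 from 9 (through 10).** O1–C2 and C2–C3 are cut and C2 becomes the carbon of an amide acetal. Because O6' of 9 is blocked and O2' is free, ring C can only close through the oxygen next to the side chain. The 6- versus 8-alkyl question is thereby answered by the protecting group and not by a selectivity.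

**9 from 8 and 5 (key disconnection).** The C8–C1'' bond (C3'–C1'' in 9) is cut and a carboxyl group is added back to C1''. This turns the side chain into the acid 4, which is the C1–C2 seco-acid of limonene with one extra methyl.
- The neighbouring cut C1''–C2'' would need a benzylic nucleophile and would have to create C2''.
- A polar C-alkylation at C8 would leave the site of attack to the ambident phenoxide.
- The decarboxylative cut fixes the site by a C–I bond and brings C2'', the isopropenyl group and the carbinol in one piece.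
- The coupling is placed at the acetophenone stage because 8 has no radical acceptor (the chromone enone comes later) and no C2 stereocentre to lose.
- The forward reaction must capture a primary homoallylic radical at a di-ortho-substituted arylnickel centre.

**5 from 4, 3, 2 and 1.** The ester 5 is the activated form of acid 4. The C5''–CH3 bond is cut (Grignard addition to the methyl ketone of 3). Acid 3 comes from aldehyde 2 and 2 from oxidative opening of limonene oxide 1 between C1 and C2. Four functional-group steps turn a commodity terpene into the whole chain, and no step touches C2''.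

**8 from 7 and 6.** The C3'–I and O6'–CH2 bonds are cut. The diol 6 has a mirror plane, so mono-protection gives one compound. Iodination must then go ortho to the remaining chelated hydroxyl.

**16 from 13 and 12.** The C–B bond is cut back to the bromide 13, made from 4-bromoresorcinol 12. Bromine–lithium exchange places boron para and ortho to the two oxygens, which direct ortho-lithiation would not do.

## Roads not taken

**Alternative 1:** the most obvious plan cuts C8–C1'' by polar alkylation.
- Forward: C-alkylation of the phenoxide of 6 with (S)-lavandulyl bromide A2, made from (S)-lavandulol A1, would give A3. Claisen–Schmidt condensation, chalcone closure and late hydration of the distal alkene would follow.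
- A2 is a β-branched homoallylic halide, not an allylic one, so SN2 at carbon is slow. O-alkylation, C3'/C5' mixtures and dialkylation of the ambident anion are to be expected.
- The alcohol that maps onto C2'' is the S enantiomer (CH2OH outranks isopropenyl), not the one that lavender oil supplies.
- Hydration of the trisubstituted alkene beside the isopropenyl group needs an epoxidation/hydride detour, and C2 is formed without control.
- The chosen plan fixes the ring position by a C–I bond and takes C2'' and the finished carbinol from limonene.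

**Alternative 2:** cut C2''–C3'' with an ene reaction.
- Forward: Lewis-acid-promoted conjugate ene reaction of the 8-prenyl acetophenone A4 with methyl vinyl ketone would give the methyl ketone A5 in one step, and methylmagnesium bromide would finish the chain.
- No catalyst-controlled intermolecular ene reaction of a trisubstituted alkene with an enone is available to set C2''.
- The Lewis acid would sit on the chelated aryl ketone and the acetal oxygens.
- A5 carries two ketones that compete for the Grignard reagent.
- The route is short but cannot defend the C2'' configuration, which the limonene plan gets for nothing.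

**Alternative 3:** strain release at C8–C1''.
- Forward: Pd-catalysed ring-opening arylation of the cyclopropanol A6 with iodide 8 (β-carbon elimination of the palladium cyclopropoxide to a homoenolate, then reductive elimination) would give the β-aryl ketone A7. Methylenation of the acetyl group and desilylation would follow.
- The C–C bond is formed by a two-electron path and the ring strain drives it.
- A6 needs its own enantioselective synthesis of several steps.
- In A7, C2'' sits α to a ketone and can epimerise during olefination, and two more steps are needed after the coupling.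
- In the chosen plan the isopropenyl group is present from the start and C2'' is never next to a carbonyl.

Key step: step 7

Assumption: 1, 6 and 12 are taken as commercial. Compound 1 is used as the cis/trans mixture derived from (R)-(+)-limonene, since both epoxide carbons lose their configuration in step 1.

## Steps

Step 1
Reactants: 1 (4R)-limonene 1,2-oxide (cis/trans mixture)
Product: 2 (3R)-6-oxo-3-(prop-1-en-2-yl)heptanal
Conditions: H5IO6 (1.1 equiv), THF/H2O, 0 °C to rt
Reagents that add atoms: water, O
Why: Acid-promoted epoxide hydrolysis and Malaprade glycol cleavage in one pot open the ring between C1 and C2; the isopropenyl group is inert to periodate and the stereocentre is not α to either new carbonyl, so it cannot epimerise.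

Step 2
Reactants: 2 (3R)-6-oxo-3-(prop-1-en-2-yl)heptanal
Product: 3 (3R)-6-oxo-3-(prop-1-en-2-yl)heptanoic acid
Conditions: NaClO2, NaH2PO4, 2-methylbut-2-ene, t-BuOH/H2O, 0 °C to rt
Reagents that add atoms: sodium chlorite, [Na+].[O-]Cl=O
Why: Pinnick oxidation converts the aldehyde and leaves the methyl ketone; 2-methylbut-2-ene scavenges HOCl faster than the isopropenyl group can react.

Step 3
Reactants: 3 (3R)-6-oxo-3-(prop-1-en-2-yl)heptanoic acid
Product: 4 (3R)-6-hydroxy-6-methyl-3-(prop-1-en-2-yl)heptanoic acid
Conditions: MeMgBr (3.5 equiv), LaCl3·2LiCl (0.3 equiv), THF, -20 to 0 °C; aq. citric acid to pH 4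
Reagents that add atoms: methylmagnesium bromide, C[Mg]Br
Why: Grignard addition to the ketone; the first equivalent forms the magnesium carboxylate, which resists further addition, so only C6 is methylated, and the lanthanum salt suppresses enolisation. The mild acidic work-up avoids cycloetherification.

Step 4
Reactants: 4 (3R)-6-hydroxy-6-methyl-3-(prop-1-en-2-yl)heptanoic acid
Product: 5 1,3-dioxoisoindolin-2-yl (3R)-6-hydroxy-6-methyl-3-(prop-1-en-2-yl)heptanoate
Conditions: N-hydroxyphthalimide, DIC, DMAP (cat.), CH2Cl2, rt
Reagents that add atoms: N-hydroxyphthalimide, O=C1c2ccccc2C(=O)N1O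
Why: Carbodiimide (Steglich) esterification gives the redox-active ester; the tertiary alcohol is too hindered to be acylated and a seven-membered lactone should not form.

Step 5
Reactants: 6 1-(2,6-dihydroxy-4-methoxyphenyl)ethan-1-one
Product: 7 1-[2-hydroxy-4-methoxy-6-(methoxymethoxy)phenyl]ethan-1-one
Conditions: MOMCl (1.05 equiv), iPr2NEt, CH2Cl2, 0 °C
Reagents that add atoms: chloromethyl methyl ether, COCCl
Why: O-Alkylation under amine base; 6 has a mirror plane, so either hydroxyl gives the same ether, and the remaining hydroxyl is held in the hydrogen bond to the carbonyl and resists a second alkylation.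

Step 6
Reactants: 7 1-[2-hydroxy-4-methoxy-6-(methoxymethoxy)phenyl]ethan-1-one
Product: 8 1-[2-hydroxy-3-iodo-4-methoxy-6-(methoxymethoxy)phenyl]ethan-1-one
Conditions: BnMe3N·ICl2 (1.05 equiv), NaHCO3, CH2Cl2/MeOH, rt
Reagents that add atoms: benzyltrimethylammonium dichloroiodate, C[N+](C)(C)Cc1ccccc1.Cl[I-]Cl
Why: Electrophilic aromatic iodination, expected ortho to the chelated 2'-OH (C3'), as is usual for hydrogen-bonded ortho-hydroxyaryl ketones, and not at C5' between the two alkoxy groups; bicarbonate removes HCl so the acetal survives. The regiochemistry would be checked by HMBC/NOE before the key step.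

Step 7
Reactants: 8 1-[2-hydroxy-3-iodo-4-methoxy-6-(methoxymethoxy)phenyl]ethan-1-one; 5 1,3-dioxoisoindolin-2-yl (3R)-6-hydroxy-6-methyl-3-(prop-1-en-2-yl)heptanoate (1.5 equiv)
Product: 9 1-{2-hydroxy-3-[(2R)-5-hydroxy-5-methyl-2-(prop-1-en-2-yl)hexyl]-4-methoxy-6-(methoxymethoxy)phenyl}ethan-1-one
Conditions: NiBr2(dme) (20 mol%), 4,4'-di-tert-butyl-2,2'-bipyridine (20 mol%), Zn dust (2.5 equiv), DMA (0.5 M), 25 °C
Reagents that add atoms: none
Why: Nickel-catalysed reductive decarboxylative cross-electrophile coupling of an N-acyloxyphthalimide with an aryl iodide, a reaction type established for primary alkyl redox-active esters. Zinc reduces the nickel bromide complex to a low-valent species that inserts into the C3'–I bond of 8; single-electron reduction of 5 then breaks the N–O bond, CO2 leaves, the primary radical at C1'' is captured by the arylnickel complex, and reductive elimination from the trivalent nickel aryl alkyl species forms C3'–C1''. No ring is closed and no stereocentre is formed: C2'' is β to the radical centre, none of its bonds is broken, and it keeps the configuration fixed in 1. The position on ring A is dictated by the C–I bond, so the C6/C8 question is settled before the coupling. The step needs capture of the homoallylic radical to outrun its 3-exo closure onto the isopropenyl group (the path to a 1,2-vinyl shift); high nickel loading and concentration serve this, and that closure is slow for but-3-enyl radicals. Compound 8 holds no radical acceptor, because the chromone enone is made only afterwards, and the chelated phenol, tertiary alcohol, acetal and ketone should all tolerate zinc in DMA at room temperature. Loss of the carboxyl carbon as CO2 turns the limonene-derived acid into the C10 chain, which completes the mapping of limonene onto the side chain.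

Step 8
Reactants: 9 1-{2-hydroxy-3-[(2R)-5-hydroxy-5-methyl-2-(prop-1-en-2-yl)hexyl]-4-methoxy-6-(methoxymethoxy)phenyl}ethan-1-one
Product: 11 8-[(2R)-5-hydroxy-5-methyl-2-(prop-1-en-2-yl)hexyl]-7-methoxy-5-(methoxymethoxy)-4H-chromen-4-one, via enaminone 10 (not isolated)
Conditions: DMF-DMA (3 equiv), toluene, 90 °C; evaporate; AcOH, CH2Cl2, 40 °C
Reagents that add atoms: N,N-dimethylformamide dimethyl acetal, COC(OC)N(C)C
Why: Condensation of the acetyl CH3 with the amide acetal gives the enaminone; acid then triggers 6-endo addition of O2' to the β-carbon and loss of dimethylamine (addition–elimination) to give the chromone. O6' is blocked, so only the oxygen next to the side chain can close and the chain ends up at C8; acetic acid is too weak to protonate the isopropenyl group.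

Step 9
Reactants: 12 4-bromobenzene-1,3-diol
Product: 13 1-bromo-2,4-bis(methoxymethoxy)benzene
Conditions: MOMCl (2.5 equiv), iPr2NEt, CH2Cl2, 0 °C to rt
Reagents that add atoms: chloromethyl methyl ether, COCCl
Why: Double O-alkylation of the two phenols under amine base.

Step 10
Reactants: 13 1-bromo-2,4-bis(methoxymethoxy)benzene
Product: 16 [2,4-bis(methoxymethoxy)phenyl]boronic acid, via aryllithium 14 (not isolated), via lithium triisopropyl arylborate 15 (not isolated)
Conditions: n-BuLi, THF, -78 °C; B(OiPr)3, -78 °C to rt; 1 M HCl to pH 6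
Reagents that add atoms: triisopropyl borate, CC(C)OB(OC(C)C)OC(C)C; water, O; n-butyllithium, [Li]CCCC (lithium of 14 and 15 only)
Why: Bromine–lithium exchange is faster than ortho-lithiation between the two acetal groups, so boron enters at the former C–Br carbon; borate trapping and hydrolysis at pH 6 give the boronic acid with the acetals intact.

Step 11
Reactants: 11 8-[(2R)-5-hydroxy-5-methyl-2-(prop-1-en-2-yl)hexyl]-7-methoxy-5-(methoxymethoxy)-4H-chromen-4-one; 16 [2,4-bis(methoxymethoxy)phenyl]boronic acid (3 equiv)
Product: 17 (2S)-2-[2,4-bis(methoxymethoxy)phenyl]-8-[(2R)-5-hydroxy-5-methyl-2-(prop-1-en-2-yl)hexyl]-7-methoxy-5-(methoxymethoxy)-2,3-dihydro-4H-chromen-4-one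
Conditions: [Rh(OH)(cod)]2 (3 mol%), (S)-2,2'-bis[bis(3,4,5-trifluorophenyl)phosphino]-6,6'-dimethoxy-1,1'-biphenyl (7 mol%), toluene/H2O (10:1), 40 °C
Reagents that add atoms: none
Why: Rhodium-catalysed asymmetric 1,4-addition of an arylboronic acid to a chromone (Hayashi–Miyaura reaction), a reaction type that has been applied to 5,7-dioxygenated chromones: transmetalation gives an aryl complex of monovalent rhodium that inserts C2=C3, and water protonates the oxa-π-allyl under neutral conditions, so ring C does not open. C2 is set by the ligand alone; the (S)-bisphosphine is expected to give 2S by the quadrant model that holds for cyclic enones, and the sense would be checked on a chromone without the side chain.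

Step 12
Reactants: 17 (2S)-2-[2,4-bis(methoxymethoxy)phenyl]-8-[(2R)-5-hydroxy-5-methyl-2-(prop-1-en-2-yl)hexyl]-7-methoxy-5-(methoxymethoxy)-2,3-dihydro-4H-chromen-4-one
Product: 19 (2S)-2-(2,4-dihydroxyphenyl)-5-hydroxy-8-[(2R)-5-hydroxy-5-methyl-2-(prop-1-en-2-yl)hexyl]-7-methoxy-2,3-dihydro-4H-chromen-4-one, via tetrakis(trimethylsilyl) ether 18 (not isolated)
Conditions: TMSOTf (8 equiv), 2,2'-bipyridyl (12 equiv), MeCN, 0 °C to rt; then H2O, rt
Reagents that add atoms: trimethylsilyl trifluoromethanesulfonate, C[Si](C)(C)OS(=O)(=O)C(F)(F)F (silicon of 18 only; none of its atoms remains in 19)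
Why: Silyl triflate/2,2'-bipyridyl cleavage of aryl methoxymethyl ethers: the acetal oxygen is silylated, bipyridyl takes up the methoxymethyl cation, and the aryl silyl ethers and the silylated C5'' alcohol are hydrolysed when water is added. The pyridine base buffers the medium, so the isopropenyl group is not protonated and ring C is not opened by base; C2 and C2'' are untouched.

## Compound list

1 | (4R)-limonene 1,2-oxide, cis/trans mixture at the epoxide | C=C(C)[C@@H]1CCC2(C)OC2C1 | starting material
2 | (3R)-6-oxo-3-(prop-1-en-2-yl)heptanal | C=C(C)[C@H](CCC(C)=O)CC=O | intermediate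
3 | (3R)-6-oxo-3-(prop-1-en-2-yl)heptanoic acid | C=C(C)[C@H](CCC(C)=O)CC(=O)O | intermediate
4 | (3R)-6-hydroxy-6-methyl-3-(prop-1-en-2-yl)heptanoic acid | C=C(C)[C@H](CCC(C)(C)O)CC(=O)O | intermediate
5 | 1,3-dioxoisoindolin-2-yl (3R)-6-hydroxy-6-methyl-3-(prop-1-en-2-yl)heptanoate | C=C(C)[C@H](CCC(C)(C)O)CC(=O)ON1C(=O)c2ccccc2C1=O | intermediate
6 | 1-(2,6-dihydroxy-4-methoxyphenyl)ethan-1-one | CC(=O)c1c(O)cc(OC)cc1O | starting material
7 | 1-[2-hydroxy-4-methoxy-6-(methoxymethoxy)phenyl]ethan-1-one | CC(=O)c1c(O)cc(OC)cc1OCOC | intermediate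
8 | 1-[2-hydroxy-3-iodo-4-methoxy-6-(methoxymethoxy)phenyl]ethan-1-one | CC(=O)c1c(O)c(I)c(OC)cc1OCOC | intermediate
9 | 1-{2-hydroxy-3-[(2R)-5-hydroxy-5-methyl-2-(prop-1-en-2-yl)hexyl]-4-methoxy-6-(methoxymethoxy)phenyl}ethan-1-one | C=C(C)[C@H](CCC(C)(C)O)Cc1c(OC)cc(OCOC)c(C(C)=O)c1O | intermediate
10 | (2E)-3-(dimethylamino)-1-{2-hydroxy-3-[(2R)-5-hydroxy-5-methyl-2-(prop-1-en-2-yl)hexyl]-4-methoxy-6-(methoxymethoxy)phenyl}prop-2-en-1-one | C=C(C)[C@H](CCC(C)(C)O)Cc1c(OC)cc(OCOC)c(C(=O)/C=C/N(C)C)c1O | intermediate (not isolated)
11 | 8-[(2R)-5-hydroxy-5-methyl-2-(prop-1-en-2-yl)hexyl]-7-methoxy-5-(methoxymethoxy)-4H-chromen-4-one | C=C(C)[C@H](CCC(C)(C)O)Cc1c(OC)cc(OCOC)c2c1occc2=O | intermediate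
12 | 4-bromobenzene-1,3-diol | Oc1ccc(Br)c(O)c1 | starting material
13 | 1-bromo-2,4-bis(methoxymethoxy)benzene | COCOc1ccc(Br)c(OCOC)c1 | intermediate
14 | [2,4-bis(methoxymethoxy)phenyl]lithium | [Li]c1ccc(OCOC)cc1OCOC | intermediate (not isolated)
15 | lithium [2,4-bis(methoxymethoxy)phenyl]tri(propan-2-yloxy)borate | [Li+].CC(C)O[B-](OC(C)C)(OC(C)C)c1ccc(OCOC)cc1OCOC | intermediate (not isolated)
16 | [2,4-bis(methoxymethoxy)phenyl]boronic acid | OB(O)c1ccc(OCOC)cc1OCOC | intermediate
17 | (2S)-2-[2,4-bis(methoxymethoxy)phenyl]-8-[(2R)-5-hydroxy-5-methyl-2-(prop-1-en-2-yl)hexyl]-7-methoxy-5-(methoxymethoxy)-2,3-dihydro-4H-chromen-4-one | C=C(C)[C@H](CCC(C)(C)O)Cc1c(OC)cc(OCOC)c2c1O[C@H](c1ccc(OCOC)cc1OCOC)CC2=O | intermediate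
18 | (2S)-2-{2,4-bis[(trimethylsilyl)oxy]phenyl}-7-methoxy-8-{(2R)-5-methyl-2-(prop-1-en-2-yl)-5-[(trimethylsilyl)oxy]hexyl}-5-[(trimethylsilyl)oxy]-2,3-dihydro-4H-chromen-4-one | C=C(C)[C@H](CCC(C)(C)O[Si](C)(C)C)Cc1c(OC)cc(O[Si](C)(C)C)c2c1O[C@H](c1ccc(O[Si](C)(C)C)cc1O[Si](C)(C)C)CC2=O | intermediate (not isolated)
19 | (2S)-2-(2,4-dihydroxyphenyl)-5-hydroxy-8-[(2R)-5-hydroxy-5-methyl-2-(prop-1-en-2-yl)hexyl]-7-methoxy-2,3-dihydro-4H-chromen-4-one | C=C(C)[C@H](CCC(C)(C)O)Cc1c(OC)cc(O)c2c1O[C@H](c1ccc(O)cc1O)CC2=O | target

## Step count and least certain steps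

Total: 12 steps. Longest linear sequence: 8 steps (1, 2, 3, 4, 7, 8, 11, 12).

**Step 7 (key step).**
- Most likely failure: the primary homoallylic radical closes 3-exo onto the isopropenyl group and reopens to the secondary radical (1,2-vinyl shift) before the nickel centre captures it, which would give a constitutional isomer of 9.
- Also possible: reductive elimination at the di-ortho-substituted, electron-rich aryl is slow, so that hydrodeiodination and alkyl dimerisation take over.
- Fallback (from 4, back at 9): a two-electron Negishi coupling.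
  - Acid 4 is converted with N-hydroxypyridine-2-thione and DCC into the thiohydroxamate ester 2-thioxopyridin-1(2H)-yl (3R)-6-hydroxy-6-methyl-3-(prop-1-en-2-yl)heptanoate F1.
  - Photolysis of F1 with iodoform (Barton decarboxylative iodination; iodine transfer is much faster than the vinyl shift) gives (5S)-5-(iodomethyl)-2,6-dimethylhept-6-en-2-ol F2.
  - TESOTf/2,6-lutidine gives the silyl ether triethyl{[(5S)-5-(iodomethyl)-2,6-dimethylhept-6-en-2-yl]oxy}silane F3.
  - Zinc dust/LiCl in THF inserts to give iodo{(2S)-5-methyl-2-(prop-1-en-2-yl)-5-[(triethylsilyl)oxy]hexyl}zinc F4.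
  - Negishi coupling of F4 (in excess) with 8 under Pd(OAc)2/SPhos gives 1-{2-hydroxy-4-methoxy-6-(methoxymethoxy)-3-[(2R)-5-methyl-2-(prop-1-en-2-yl)-5-[(triethylsilyl)oxy]hexyl]phenyl}ethan-1-one F5.
  - HF·pyridine in THF/pyridine removes the silyl group and returns 9.

**Step 6.**
- Most likely failure: iodination at C5' (para to the hydroxyl) or double iodination, which would place the chain at C6 of the flavanone.
- Fallback (from 6, back at 8): the order is inverted so that symmetry fixes the C–I position.
  - Mono-iodination of the symmetric diol 6 can give only 1-(2,6-dihydroxy-3-iodo-4-methoxyphenyl)ethan-1-one F6.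
  - MOMCl/iPr2NEt then alkylates the hydroxyl remote from iodine, which is less hindered and, being the less acidic one, the weaker partner in the hydrogen bond to the carbonyl. This gives 8.

**Step 11.**
- Most likely failure: slow insertion and protodeboronation of the ortho-alkoxy, electron-rich boronic acid on an electron-rich chromone, or poor facial selectivity.
- Fallback (from 9, back at 17): ring C is closed at O1–C2 instead.
  - Claisen–Schmidt condensation of 9 with 2,4-bis(methoxymethoxy)benzaldehyde (KOH, EtOH) gives the chalcone (2E)-3-[2,4-bis(methoxymethoxy)phenyl]-1-{2-hydroxy-3-[(2R)-5-hydroxy-5-methyl-2-(prop-1-en-2-yl)hexyl]-4-methoxy-6-(methoxymethoxy)phenyl}prop-2-en-1-one F7.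
  - NaOAc in refluxing EtOH closes it to 17 together with its C2 epimer, (2R)-2-[2,4-bis(methoxymethoxy)phenyl]-8-[(2R)-5-hydroxy-5-methyl-2-(prop-1-en-2-yl)hexyl]-7-methoxy-5-(methoxymethoxy)-2,3-dihydro-4H-chromen-4-one F8.
  - The epimers are separated by HPLC on a chiral stationary phase; F8 is returned to the NaOAc conditions, where it re-equilibrates through F7.

**Step 12.**
- Most likely failure: Lewis-acid-induced ionisation at C5'' or protonation of the isopropenyl group followed by cycloetherification, or incomplete cleavage of the two ring-B acetals.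
- Fallback (from 12 and 11, back at 19): ring B is carried with fluoride-labile groups.
  - Silylation of 12 (TBSCl, imidazole) gives [(4-bromo-1,3-phenylene)bis(oxy)]bis[tert-butyl(dimethyl)silane] F9.
  - Miyaura borylation (Pd(dppf)Cl2, B2pin2, KOAc), which avoids an ortho-lithiated silyl ether, gives 2-{2,4-bis[(tert-butyldimethylsilyl)oxy]phenyl}-4,4,5,5-tetramethyl-1,3,2-dioxaborolane F10.
  - Addition of F10 to 11 under the conditions of step 11 gives (2S)-2-{2,4-bis[(tert-butyldimethylsilyl)oxy]phenyl}-8-[(2R)-5-hydroxy-5-methyl-2-(prop-1-en-2-yl)hexyl]-7-methoxy-5-(methoxymethoxy)-2,3-dihydro-4H-chromen-4-one F11.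
  - The 5-O acetal, which lies next to the carbonyl and is open to chelation, is removed with MgBr2·OEt2 to give (2S)-2-{2,4-bis[(tert-butyldimethylsilyl)oxy]phenyl}-5-hydroxy-8-[(2R)-5-hydroxy-5-methyl-2-(prop-1-en-2-yl)hexyl]-7-methoxy-2,3-dihydro-4H-chromen-4-one F12.
  - KHF2 in MeOH at room temperature cleaves the aryl silyl ethers and gives 19.

## Further compounds

F1 | step 7 | 2-thioxopyridin-1(2H)-yl (3R)-6-hydroxy-6-methyl-3-(prop-1-en-2-yl)heptanoate | C=C(C)[C@H](CCC(C)(C)O)CC(=O)On1ccccc1=S
F2 | step 7 | (5S)-5-(iodomethyl)-2,6-dimethylhept-6-en-2-ol | C=C(C)[C@H](CCC(C)(C)O)CI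
F3 | step 7 | triethyl{[(5S)-5-(iodomethyl)-2,6-dimethylhept-6-en-2-yl]oxy}silane | C=C(C)[C@H](CCC(C)(C)O[Si](CC)(CC)CC)CI
F4 | step 7 | iodo{(2S)-5-methyl-2-(prop-1-en-2-yl)-5-[(triethylsilyl)oxy]hexyl}zinc | C=C(C)[C@H](CCC(C)(C)O[Si](CC)(CC)CC)C[Zn]I
F5 | step 7 | 1-{2-hydroxy-4-methoxy-6-(methoxymethoxy)-3-[(2R)-5-methyl-2-(prop-1-en-2-yl)-5-[(triethylsilyl)oxy]hexyl]phenyl}ethan-1-one | C=C(C)[C@H](CCC(C)(C)O[Si](CC)(CC)CC)Cc1c(OC)cc(OCOC)c(C(C)=O)c1O
F6 | step 6 | 1-(2,6-dihydroxy-3-iodo-4-methoxyphenyl)ethan-1-one | CC(=O)c1c(O)cc(OC)c(I)c1O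
F7 | step 11 | (2E)-3-[2,4-bis(methoxymethoxy)phenyl]-1-{2-hydroxy-3-[(2R)-5-hydroxy-5-methyl-2-(prop-1-en-2-yl)hexyl]-4-methoxy-6-(methoxymethoxy)phenyl}prop-2-en-1-one | C=C(C)[C@H](CCC(C)(C)O)Cc1c(OC)cc(OCOC)c(C(=O)/C=C/c2ccc(OCOC)cc2OCOC)c1O
F8 | step 11 | (2R)-2-[2,4-bis(methoxymethoxy)phenyl]-8-[(2R)-5-hydroxy-5-methyl-2-(prop-1-en-2-yl)hexyl]-7-methoxy-5-(methoxymethoxy)-2,3-dihydro-4H-chromen-4-one | C=C(C)[C@H](CCC(C)(C)O)Cc1c(OC)cc(OCOC)c2c1O[C@@H](c1ccc(OCOC)cc1OCOC)CC2=O
F9 | step 12 | [(4-bromo-1,3-phenylene)bis(oxy)]bis[tert-butyl(dimethyl)silane] | CC(C)(C)[Si](C)(C)Oc1ccc(Br)c(O[Si](C)(C)C(C)(C)C)c1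
F10 | step 12 | 2-{2,4-bis[(tert-butyldimethylsilyl)oxy]phenyl}-4,4,5,5-tetramethyl-1,3,2-dioxaborolane | CC(C)(C)[Si](C)(C)Oc1ccc(B2OC(C)(C)C(C)(C)O2)c(O[Si](C)(C)C(C)(C)C)c1
F11 | step 12 | (2S)-2-{2,4-bis[(tert-butyldimethylsilyl)oxy]phenyl}-8-[(2R)-5-hydroxy-5-methyl-2-(prop-1-en-2-yl)hexyl]-7-methoxy-5-(methoxymethoxy)-2,3-dihydro-4H-chromen-4-one | C=C(C)[C@H](CCC(C)(C)O)Cc1c(OC)cc(OCOC)c2c1O[C@H](c1ccc(O[Si](C)(C)C(C)(C)C)cc1O[Si](C)(C)C(C)(C)C)CC2=O
F12 | step 12 | (2S)-2-{2,4-bis[(tert-butyldimethylsilyl)oxy]phenyl}-5-hydroxy-8-[(2R)-5-hydroxy-5-methyl-2-(prop-1-en-2-yl)hexyl]-7-methoxy-2,3-dihydro-4H-chromen-4-one | C=C(C)[C@H](CCC(C)(C)O)Cc1c(OC)cc(O)c2c1O[C@H](c1ccc(O[Si](C)(C)C(C)(C)C)cc1O[Si](C)(C)C(C)(C)C)CC2=O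
A1 | alternative 1 | (2S)-5-methyl-2-(prop-1-en-2-yl)hex-4-en-1-ol, (S)-lavandulol | C=C(C)[C@H](CC=C(C)C)CO
A2 | alternative 1 | (2S)-1-bromo-5-methyl-2-(prop-1-en-2-yl)hex-4-ene, (S)-lavandulyl bromide | C=C(C)[C@H](CC=C(C)C)CBr
A3 | alternative 1 | 1-{2,6-dihydroxy-4-methoxy-3-[(2R)-5-methyl-2-(prop-1-en-2-yl)hex-4-en-1-yl]phenyl}ethan-1-one | C=C(C)[C@H](CC=C(C)C)Cc1c(OC)cc(O)c(C(C)=O)c1O
A4 | alternative 2 | 1-[2-hydroxy-4-methoxy-6-(methoxymethoxy)-3-(3-methylbut-2-en-1-yl)phenyl]ethan-1-one | CC(C)=CCc1c(OC)cc(OCOC)c(C(C)=O)c1O
A5 | alternative 2 | 1-{2-hydroxy-4-methoxy-6-(methoxymethoxy)-3-[5-oxo-2-(prop-1-en-2-yl)hexyl]phenyl}ethan-1-one, racemic | C=C(C)C(CCC(C)=O)Cc1c(OC)cc(OCOC)c(C(C)=O)c1O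
A6 | alternative 3 | (2R)-1-methyl-2-{3-methyl-3-[(triethylsilyl)oxy]butyl}cyclopropan-1-ol, either configuration at C1 | CC1(O)C[C@H]1CCC(C)(C)O[Si](CC)(CC)CC
A7 | alternative 3 | (3R)-3-{[3-acetyl-2-hydroxy-6-methoxy-4-(methoxymethoxy)phenyl]methyl}-6-methyl-6-[(triethylsilyl)oxy]heptan-2-one | CC(=O)[C@H](CCC(C)(C)O[Si](CC)(CC)CC)Cc1c(OC)cc(OCOC)c(C(C)=O)c1O
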